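**Retrosynthetic overview** (germacrane numbering: ring C1–C10; lactone O–C6, C7, C11(=C13), C12; C14 on C10; C15 on C4)
1. Target ⇐ bis-TBS ether ⇐ ring-closing metathesis at C1=C10; the ten-membered carbocycle is formed last.
2. Metathesis precursor ⇐ C9 acetylation and C8 (S)-2-methylbutanoylation of the coupling product.
3. Key disconnection C7–C8: Barbier allylation of an α-silyloxy aldehyde (C8–C10, C14) with a 3-(bromomethyl)butenolide (C1–C7, C11–C13, C15). The butenolide ring, made before the coupling, becomes the α-methylene-γ-lactone, and C7 and C8 are set.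
4. Bromobutenolide ⇐ carbonylative lactonisation of a Z-iodoallylic alcohol ⇐ asymmetric alkynylation (C6) of a trisubstituted enal; the enal ⇐ but-2-yne-1,4-diol by hydroalumination–iodination and Negishi coupling.
5. Aldehyde ⇐ (S)-diol from hydrolytic kinetic resolution of a vinyl epoxide (C9) ⇐ 2-methylidenepropane-1,3-diol.

Abbreviations: TBS = tert-butyldimethylsilyl, TES = triethylsilyl, PMB = 4-methoxybenzyl.
Assumption: but-3-en-1-ylzinc bromide (0.5 M in THF) is bought as such.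
The sense of induction of (S,S)-ProPhenol in step 6 is assigned by analogy and must be confirmed on the first run; none of the steps has been run.

**Enal (C1–C6, C15)**

Step 1
Reactants: 1 but-2-yne-1,4-diol
Product: 2 4-[(tert-butyldimethylsilyl)oxy]but-2-yn-1-ol
Conditions: NaH (1.0 equiv), THF, 0 °C; TBSCl (1.0 equiv), 0 °C → rt
Reagents that add atoms: tert-butyldimethylsilyl chloride, CC(C)(C)[Si](C)(C)Cl
Why: Monosilylation of a symmetric diol through its sparingly soluble monosodium alkoxide (O-silylation) gives mainly the mono-TBS ether; no stereocenter is involved.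

Step 2
Reactants: 2 4-[(tert-butyldimethylsilyl)oxy]but-2-yn-1-ol
Product: 4 (Z)-4-[(tert-butyldimethylsilyl)oxy]-3-iodobut-2-en-1-ol, via alkenylaluminate 3 (not isolated)
Conditions: NaAlH2(OCH2CH2OMe)2 (1.5 equiv), THF, 0 °C; then I2, THF, −78 → 0 °C
Reagents that add atoms: iodine, II
Why: Hydroxyl-directed trans-hydroalumination puts aluminium on the alkyne carbon remote from the OH in a five-membered aluminate, and iodinolysis with retention gives the Z-iodide (iodine cis to CH2OH), which fixes the later C4=C5 geometry.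

Step 3
Reactants: 4 (Z)-4-[(tert-butyldimethylsilyl)oxy]-3-iodobut-2-en-1-ol; 5 but-3-en-1-ylzinc bromide
Product: 6 (E)-3-{[(tert-butyldimethylsilyl)oxy]methyl}hepta-2,6-dien-1-ol
Conditions: Pd(dppf)Cl2 (5 mol%), 5 (3 equiv), THF, rt → 45 °C
Reagents that add atoms: none
Why: Negishi sp2–sp3 cross-coupling proceeds with retention of olefin geometry and tolerates the free hydroxyl, so the butenyl chain (C1–C3) ends up cis to the CH2OH carbon (future C6).

Step 4
Reactants: 6 (E)-3-{[(tert-butyldimethylsilyl)oxy]methyl}hepta-2,6-dien-1-ol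
Product: 7 (E)-3-{[(tert-butyldimethylsilyl)oxy]methyl}hepta-2,6-dienal
Conditions: MnO2 (20 equiv), CH2Cl2, rt
Reagents that add atoms: none
Why: MnO2 oxidises only the allylic alcohol under neutral conditions (allylic oxidation), so the trisubstituted enal forms without E/Z isomerisation.

**Bromobutenolide (C1–C7, C11–C13, C15)**

Step 5
Reactants: 8 prop-2-yn-1-ol
Product: 9 1-methoxy-4-[(prop-2-yn-1-yloxy)methyl]benzene (PMB propargyl ether)
Conditions: NaH, PMBCl, Bu4NI (cat.), THF, 0 °C → rt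
Reagents that add atoms: 4-methoxybenzyl chloride, COc1ccc(CCl)cc1
Why: Williamson etherification of the alkoxide with the benzylic chloride gives the PMB ether that later distinguishes O13 from the TBS-protected O15.

Step 6
Reactants: 7 (E)-3-{[(tert-butyldimethylsilyl)oxy]methyl}hepta-2,6-dienal; 9 1-methoxy-4-[(prop-2-yn-1-yloxy)methyl]benzene
Product: 11 (4R,5E)-6-{[(tert-butyldimethylsilyl)oxy]methyl}-1-[(4-methoxybenzyl)oxy]deca-5,9-dien-2-yn-4-ol, via alkynylzinc 10 (not isolated)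
Conditions: Me2Zn (3 equiv), 9 (3 equiv), (S,S)-ProPhenol (20 mol%), Ph3P=O (40 mol%), toluene, 0–4 °C, 48 h
Reagents that add atoms: none
Why: Zinc–ProPhenol-catalysed asymmetric alkynylation: the alkynylzinc made from 9 and Me2Zn adds 1,2 to the enal inside the chiral dinuclear zinc pocket and sets C6 as R (to be checked by Mosher esters; the ligand antipode gives the enantiomer).

Step 7
Reactants: 11 (4R,5E)-6-{[(tert-butyldimethylsilyl)oxy]methyl}-1-[(4-methoxybenzyl)oxy]deca-5,9-dien-2-yn-4-ol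
Product: 13 (2Z,4R,5E)-6-{[(tert-butyldimethylsilyl)oxy]methyl}-2-iodo-1-[(4-methoxybenzyl)oxy]deca-2,5,9-trien-4-ol, via alkenylaluminate 12 (not isolated)
Conditions: NaAlH2(OCH2CH2OMe)2 (1.5 equiv), THF, 0 °C; then I2, THF, −78 → 0 °C
Reagents that add atoms: iodine, II
Why: Hydroxyl-directed trans-hydroalumination (H to C7, Al to C11) and iodinolysis with retention place iodine cis to the C6 carbinol, the geometry needed for lactonisation, and C6 is untouched.

Step 8
Reactants: 13 (2Z,4R,5E)-6-{[(tert-butyldimethylsilyl)oxy]methyl}-2-iodo-1-[(4-methoxybenzyl)oxy]deca-2,5,9-trien-4-ol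
Product: 14 (5R)-5-[(1E)-2-{[(tert-butyldimethylsilyl)oxy]methyl}hexa-1,5-dien-1-yl]-3-{[(4-methoxybenzyl)oxy]methyl}furan-2(5H)-one
Conditions: Pd(PPh3)2Cl2 (5 mol%), CO (1 atm), K2CO3 (2 equiv), THF, rt → 40 °C
Reagents that add atoms: carbon monoxide, [C-]#[O+]
Why: Carbonylative lactonisation: oxidative addition of zerovalent palladium into the vinyl iodide, CO insertion and capture of the acylpalladium by the cis C6 hydroxyl close the butenolide with retention at C6, the mild heterogeneous base limiting γ-epimerisation.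

Step 9
Reactants: 14 (5R)-5-[(1E)-2-{[(tert-butyldimethylsilyl)oxy]methyl}hexa-1,5-dien-1-yl]-3-{[(4-methoxybenzyl)oxy]methyl}furan-2(5H)-one
Product: 15 (5R)-5-[(1E)-2-{[(tert-butyldimethylsilyl)oxy]methyl}hexa-1,5-dien-1-yl]-3-(hydroxymethyl)furan-2(5H)-one
Conditions: DDQ (1.3 equiv), CH2Cl2/pH 7 phosphate buffer (10:1), 0 °C
Reagents that add atoms: none
Why: Oxidative PMB ether cleavage by DDQ (hydride abstraction, then hydrolysis of the oxocarbenium ion) frees the C13 alcohol while the TBS ether, the olefins and the butenolide are inert.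

Step 10
Reactants: 15 (5R)-5-[(1E)-2-{[(tert-butyldimethylsilyl)oxy]methyl}hexa-1,5-dien-1-yl]-3-(hydroxymethyl)furan-2(5H)-one
Product: 16 (5R)-3-(bromomethyl)-5-[(1E)-2-{[(tert-butyldimethylsilyl)oxy]methyl}hexa-1,5-dien-1-yl]furan-2(5H)-one
Conditions: CBr4, PPh3, CH2Cl2, 0 °C
Reagents that add atoms: tetrabromomethane, BrC(Br)(Br)Br
Why: Appel bromination converts the primary allylic alcohol into the bromide by SN2 displacement of the alkoxyphosphonium ion under neutral conditions that do not epimerise the γ-stereocenter.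

**Aldehyde (C8–C10, C14)**

Step 11
Reactants: 17 2-methylidenepropane-1,3-diol
Product: 18 2-{[(tert-butyldimethylsilyl)oxy]methyl}prop-2-en-1-ol
Conditions: NaH (1.0 equiv), THF, 0 °C; TBSCl (1.0 equiv), 0 °C → rt
Reagents that add atoms: tert-butyldimethylsilyl chloride, CC(C)(C)[Si](C)(C)Cl
Why: Monosilylation of the symmetric diol through its monosodium alkoxide (O-silylation) differentiates the two hydroxymethyl groups.

Step 12
Reactants: 18 2-{[(tert-butyldimethylsilyl)oxy]methyl}prop-2-en-1-ol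
Product: 19 2-{[(tert-butyldimethylsilyl)oxy]methyl}prop-2-enal
Conditions: MnO2 (20 equiv), CH2Cl2, rt
Reagents that add atoms: none
Why: Chemoselective allylic oxidation with MnO2 gives the α-substituted acrolein without over-oxidation.

Step 13
Reactants: 19 2-{[(tert-butyldimethylsilyl)oxy]methyl}prop-2-enal
Product: 20 racemic tert-butyldimethyl{[2-(oxiran-2-yl)prop-2-en-1-yl]oxy}silane
Conditions: Me3S+ I−, n-BuLi, THF, −10 °C; then 19, −10 °C → rt
Reagents that add atoms: trimethylsulfonium iodide, C[S+](C)C.[I-]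
Why: Corey–Chaykovsky epoxidation: the unstabilised sulfonium ylide adds 1,2 to the enal and the betaine closes to the vinyl epoxide, formed as the racemate.

Step 14
Reactants: 20 racemic tert-butyldimethyl{[2-(oxiran-2-yl)prop-2-en-1-yl]oxy}silane
Product: 21 (2S)-3-{[(tert-butyldimethylsilyl)oxy]methyl}but-3-ene-1,2-diol
Conditions: (R,R)-(salen)Co(OAc) (trivalent cobalt; salen = N,N'-bis(3,5-di-tert-butylsalicylidene)cyclohexane-1,2-diamine dianion; 1 mol%), H2O (0.45 equiv), THF, 0 °C → rt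
Reagents that add atoms: water, O
Why: Jacobsen hydrolytic kinetic resolution: the cobalt–salen catalyst hydrolyses only the (S)-epoxide at its terminal carbon, so C9 of the diol is S with its C–O bond never broken, and the slow (R)-epoxide is removed by chromatography.

Step 15
Reactants: 21 (2S)-3-{[(tert-butyldimethylsilyl)oxy]methyl}but-3-ene-1,2-diol
Product: 22 (2S)-3-{[(tert-butyldimethylsilyl)oxy]methyl}-1,2-bis[(triethylsilyl)oxy]but-3-ene
Conditions: TESCl (2.5 equiv), imidazole, DMAP (cat.), CH2Cl2, 0 °C → rt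
Reagents that add atoms: chlorotriethylsilane, CC[Si](Cl)(CC)CC
Why: Silyl ether formation on both hydroxyls gives a non-chelating silyl group on O9 for the later Felkin-controlled addition; no stereochemical change.

Step 16
Reactants: 22 (2S)-3-{[(tert-butyldimethylsilyl)oxy]methyl}-1,2-bis[(triethylsilyl)oxy]but-3-ene
Product: 23 (2S)-3-{[(tert-butyldimethylsilyl)oxy]methyl}-2-[(triethylsilyl)oxy]but-3-en-1-ol
Conditions: HF·pyridine, pyridine, THF, 0 °C, stopped at full conversion of 22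
Reagents that add atoms: none
Why: Kinetically selective desilylation: the unhindered primary TES ether is cleaved by buffered HF·pyridine much faster than the secondary TES and the primary TBS ethers.

Step 17
Reactants: 23 (2S)-3-{[(tert-butyldimethylsilyl)oxy]methyl}-2-[(triethylsilyl)oxy]but-3-en-1-ol
Product: 24 (2S)-3-{[(tert-butyldimethylsilyl)oxy]methyl}-2-[(triethylsilyl)oxy]but-3-enal
Conditions: Dess–Martin periodinane (1.3 equiv), pyridine (3 equiv), CH2Cl2, 0 °C; used crude at once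
Reagents that add atoms: none
Why: Dess–Martin oxidation under buffered, non-enolising conditions gives the α-silyloxy β,γ-unsaturated aldehyde without epimerisation at C9 or migration of the double bond.

**Coupling and endgame**

Step 18
Reactants: 16 (5R)-3-(bromomethyl)-5-[(1E)-2-{[(tert-butyldimethylsilyl)oxy]methyl}hexa-1,5-dien-1-yl]furan-2(5H)-one; 24 (2S)-3-{[(tert-butyldimethylsilyl)oxy]methyl}-2-[(triethylsilyl)oxy]but-3-enal
Product: 26 (4R,5R)-4-[(1R,2S)-3-{[(tert-butyldimethylsilyl)oxy]methyl}-1-hydroxy-2-[(triethylsilyl)oxy]but-3-en-1-yl]-5-[(1E)-2-{[(tert-butyldimethylsilyl)oxy]methyl}hexa-1,5-dien-1-yl]-3-methylideneoxolan-2-one, via allylzinc bromide 25 (not isolated)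
Conditions: Zn dust (activated, 3 equiv), 16 (1.2 equiv), THF/sat. aq. NH4Cl (2:1), 0 °C → rt
Reagents that add atoms: none
Why: Barbier allylation: the allylzinc reacts at its γ-carbon (C7) through a closed chair transition state on the ring face anti to the C6 side chain (trans lactone), the ring-locked E-type geometry gives the anti C7/C8 relationship, and polar Felkin–Anh addition to the α-silyloxy aldehyde gives the 8,9-anti diol, so all three control elements reinforce one another.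

Step 19
Reactants: 26 (4R,5R)-4-[(1R,2S)-3-{[(tert-butyldimethylsilyl)oxy]methyl}-1-hydroxy-2-[(triethylsilyl)oxy]but-3-en-1-yl]-5-[(1E)-2-{[(tert-butyldimethylsilyl)oxy]methyl}hexa-1,5-dien-1-yl]-3-methylideneoxolan-2-one; 27 (2S)-2-methylbutanoic acid
Product: 29 (1R,2S)-3-{[(tert-butyldimethylsilyl)oxy]methyl}-1-{(2R,3S)-2-[(1E)-2-{[(tert-butyldimethylsilyl)oxy]methyl}hexa-1,5-dien-1-yl]-4-methylidene-5-oxooxolan-3-yl}-2-[(triethylsilyl)oxy]but-3-en-1-yl (2S)-2-methylbutanoate, via mixed anhydride 28 (not isolated)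
Conditions: 27 (3 equiv), 2,4,6-trichlorobenzoyl chloride, Et3N, THF, rt; then 26, DMAP, toluene, rt
Reagents that add atoms: none
Why: Yamaguchi esterification: the DMAP-activated mixed anhydride acylates the hindered C8 hydroxyl faster than it can translactonise onto C12, with retention at C8 and no epimerisation of the acid.

Step 20
Reactants: 29 (1R,2S)-3-{[(tert-butyldimethylsilyl)oxy]methyl}-1-{(2R,3S)-2-[(1E)-2-{[(tert-butyldimethylsilyl)oxy]methyl}hexa-1,5-dien-1-yl]-4-methylidene-5-oxooxolan-3-yl}-2-[(triethylsilyl)oxy]but-3-en-1-yl (2S)-2-methylbutanoate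
Product: 30 (1R,2S)-3-{[(tert-butyldimethylsilyl)oxy]methyl}-1-{(2R,3S)-2-[(1E)-2-{[(tert-butyldimethylsilyl)oxy]methyl}hexa-1,5-dien-1-yl]-4-methylidene-5-oxooxolan-3-yl}-2-hydroxybut-3-en-1-yl (2S)-2-methylbutanoate
Conditions: PPTS (0.3 equiv), MeOH/CH2Cl2 (1:3), 0 °C, monitored
Reagents that add atoms: none
Why: Acid-catalysed methanolysis (selective desilylation) removes the secondary TES ether far faster than the two primary TBS ethers, and the weakly acidic medium prevents acyl migration from O8 to O9.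

Step 21
Reactants: 30 (1R,2S)-3-{[(tert-butyldimethylsilyl)oxy]methyl}-1-{(2R,3S)-2-[(1E)-2-{[(tert-butyldimethylsilyl)oxy]methyl}hexa-1,5-dien-1-yl]-4-methylidene-5-oxooxolan-3-yl}-2-hydroxybut-3-en-1-yl (2S)-2-methylbutanoate
Product: 31 (1R,2S)-2-acetoxy-3-{[(tert-butyldimethylsilyl)oxy]methyl}-1-{(2R,3S)-2-[(1E)-2-{[(tert-butyldimethylsilyl)oxy]methyl}hexa-1,5-dien-1-yl]-4-methylidene-5-oxooxolan-3-yl}but-3-en-1-yl (2S)-2-methylbutanoate
Conditions: Ac2O, pyridine, DMAP (cat.), CH2Cl2, 0 °C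
Reagents that add atoms: acetic anhydride, CC(=O)OC(C)=O
Why: DMAP-catalysed acetylation (nucleophilic acyl transfer) of the C9 hydroxyl proceeds with retention at C9 and is run immediately so that no acyl migration occurs.

Step 22
Reactants: 31 (1R,2S)-2-acetoxy-3-{[(tert-butyldimethylsilyl)oxy]methyl}-1-{(2R,3S)-2-[(1E)-2-{[(tert-butyldimethylsilyl)oxy]methyl}hexa-1,5-dien-1-yl]-4-methylidene-5-oxooxolan-3-yl}but-3-en-1-yl (2S)-2-methylbutanoate
Product: 32 (3aS,4R,5S,6Z,10E,11aR)-5-acetoxy-6,10-bis({[tert-butyldimethylsilyl]oxy}methyl)-3-methylidene-2-oxo-2,3,3a,4,5,8,9,11a-octahydrocyclodeca[b]furan-4-yl (2S)-2-methylbutanoate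
Conditions: second-generation Hoveyda–Grubbs catalyst RuCl2(=CH-C6H4-2-OiPr)(SIMes) (2 × 10 mol%), 1,4-benzoquinone (20 mol%), toluene (0.5 mM), 80 °C, argon sparge
Reagents that add atoms: none
Why: Ring-closing metathesis: the ruthenium carbene loads on the unhindered C1 vinyl group and closes onto the 1,1-disubstituted C10 methylene with loss of ethylene, and the ten-membered ring bearing the cis C4=C5 olefin and the trans-fused lactone should favour the cis (6Z) trisubstituted olefin.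

Step 23
Reactants: 32 (3aS,4R,5S,6Z,10E,11aR)-5-acetoxy-6,10-bis({[tert-butyldimethylsilyl]oxy}methyl)-3-methylidene-2-oxo-2,3,3a,4,5,8,9,11a-octahydrocyclodeca[b]furan-4-yl (2S)-2-methylbutanoate
Product: 33 (3aS,4R,5S,6Z,10E,11aR)-5-acetoxy-6,10-bis(hydroxymethyl)-3-methylidene-2-oxo-2,3,3a,4,5,8,9,11a-octahydrocyclodeca[b]furan-4-yl (2S)-2-methylbutanoate (target)
Conditions: HF·pyridine, pyridine, THF, 0 °C → rt
Reagents that add atoms: none
Why: Fluoride-mediated desilylation with buffered HF·pyridine cleaves both primary TBS ethers while the two esters and the α-methylene lactone survive and, the medium being acidic, no acyl migration to the new primary hydroxyls occurs.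

**Compound list**
1 | but-2-yne-1,4-diol | OCC#CCO | starting material
2 | 4-[(tert-butyldimethylsilyl)oxy]but-2-yn-1-ol | OCC#CCO[Si](C)(C)C(C)(C)C | intermediate
3 | sodium cyclic alkenylaluminate from 2 (five-membered 1,2-oxaluminole, Al on the carbon bearing CH2OTBS, two 2-methoxyethoxy ligands) | [Na+].COCCO[Al-]1(OCCOC)OCC=C1CO[Si](C)(C)C(C)(C)C | intermediate
4 | (Z)-4-[(tert-butyldimethylsilyl)oxy]-3-iodobut-2-en-1-ol | OC/C=C(\I)CO[Si](C)(C)C(C)(C)C | intermediate
5 | but-3-en-1-ylzinc bromide | C=CCC[Zn]Br | starting material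
6 | (E)-3-{[(tert-butyldimethylsilyl)oxy]methyl}hepta-2,6-dien-1-ol | OC/C=C(\CCC=C)CO[Si](C)(C)C(C)(C)C | intermediate
7 | (E)-3-{[(tert-butyldimethylsilyl)oxy]methyl}hepta-2,6-dienal | O=C/C=C(\CCC=C)CO[Si](C)(C)C(C)(C)C | intermediate
8 | prop-2-yn-1-ol | C#CCO | starting material
9 | 1-methoxy-4-[(prop-2-yn-1-yloxy)methyl]benzene | C#CCOCc1ccc(OC)cc1 | intermediate
10 | methyl{3-[(4-methoxybenzyl)oxy]prop-1-yn-1-yl}zinc | C[Zn]C#CCOCc1ccc(OC)cc1 | intermediate
11 | (4R,5E)-6-{[(tert-butyldimethylsilyl)oxy]methyl}-1-[(4-methoxybenzyl)oxy]deca-5,9-dien-2-yn-4-ol | O[C@@H](C#CCOCc1ccc(OC)cc1)/C=C(/CO[Si](C)(C)C(C)(C)C)CCC=C | intermediate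
12 | sodium cyclic alkenylaluminate from 11 (1,2-oxaluminole, Al on C11, O on C6) | [Na+].COCCO[Al-]1(OCCOC)O[C@@H](C=C1COCc2ccc(OC)cc2)/C=C(/CO[Si](C)(C)C(C)(C)C)CCC=C | intermediate
13 | (2Z,4R,5E)-6-{[(tert-butyldimethylsilyl)oxy]methyl}-2-iodo-1-[(4-methoxybenzyl)oxy]deca-2,5,9-trien-4-ol | O[C@@H](/C=C(\I)COCc1ccc(OC)cc1)/C=C(/CO[Si](C)(C)C(C)(C)C)CCC=C | intermediate
14 | (5R)-5-[(1E)-2-{[(tert-butyldimethylsilyl)oxy]methyl}hexa-1,5-dien-1-yl]-3-{[(4-methoxybenzyl)oxy]methyl}furan-2(5H)-one | O=C1O[C@@H](C=C1COCc2ccc(OC)cc2)/C=C(/CO[Si](C)(C)C(C)(C)C)CCC=C | intermediate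
15 | (5R)-5-[(1E)-2-{[(tert-butyldimethylsilyl)oxy]methyl}hexa-1,5-dien-1-yl]-3-(hydroxymethyl)furan-2(5H)-one | O=C1O[C@@H](C=C1CO)/C=C(/CO[Si](C)(C)C(C)(C)C)CCC=C | intermediate
16 | (5R)-3-(bromomethyl)-5-[(1E)-2-{[(tert-butyldimethylsilyl)oxy]methyl}hexa-1,5-dien-1-yl]furan-2(5H)-one | O=C1O[C@@H](C=C1CBr)/C=C(/CO[Si](C)(C)C(C)(C)C)CCC=C | intermediate
17 | 2-methylidenepropane-1,3-diol | C=C(CO)CO | starting material
18 | 2-{[(tert-butyldimethylsilyl)oxy]methyl}prop-2-en-1-ol | C=C(CO)CO[Si](C)(C)C(C)(C)C | intermediate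
19 | 2-{[(tert-butyldimethylsilyl)oxy]methyl}prop-2-enal | C=C(C=O)CO[Si](C)(C)C(C)(C)C | intermediate
20 | racemic tert-butyldimethyl{[2-(oxiran-2-yl)prop-2-en-1-yl]oxy}silane | C=C(CO[Si](C)(C)C(C)(C)C)C1CO1 | intermediate
21 | (2S)-3-{[(tert-butyldimethylsilyl)oxy]methyl}but-3-ene-1,2-diol | C=C(CO[Si](C)(C)C(C)(C)C)[C@H](O)CO | intermediate
22 | (2S)-3-{[(tert-butyldimethylsilyl)oxy]methyl}-1,2-bis[(triethylsilyl)oxy]but-3-ene | C=C(CO[Si](C)(C)C(C)(C)C)[C@H](O[Si](CC)(CC)CC)CO[Si](CC)(CC)CC | intermediate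
23 | (2S)-3-{[(tert-butyldimethylsilyl)oxy]methyl}-2-[(triethylsilyl)oxy]but-3-en-1-ol | C=C(CO[Si](C)(C)C(C)(C)C)[C@H](O[Si](CC)(CC)CC)CO | intermediate
24 | (2S)-3-{[(tert-butyldimethylsilyl)oxy]methyl}-2-[(triethylsilyl)oxy]but-3-enal | C=C(CO[Si](C)(C)C(C)(C)C)[C@H](O[Si](CC)(CC)CC)C=O | intermediate
25 | bromo({(5R)-5-[(1E)-2-{[(tert-butyldimethylsilyl)oxy]methyl}hexa-1,5-dien-1-yl]-2-oxo-2,5-dihydrofuran-3-yl}methyl)zinc | Br[Zn]CC1=C[C@H](OC1=O)/C=C(/CO[Si](C)(C)C(C)(C)C)CCC=C | intermediate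
26 | (4R,5R)-4-[(1R,2S)-3-{[(tert-butyldimethylsilyl)oxy]methyl}-1-hydroxy-2-[(triethylsilyl)oxy]but-3-en-1-yl]-5-[(1E)-2-{[(tert-butyldimethylsilyl)oxy]methyl}hexa-1,5-dien-1-yl]-3-methylideneoxolan-2-one | C=C1C(=O)O[C@H](/C=C(/CO[Si](C)(C)C(C)(C)C)CCC=C)[C@H]1[C@@H](O)[C@@H](O[Si](CC)(CC)CC)C(=C)CO[Si](C)(C)C(C)(C)C | intermediate
27 | (2S)-2-methylbutanoic acid | CC[C@H](C)C(=O)O | starting material
28 | (2S)-2-methylbutanoic 2,4,6-trichlorobenzoic anhydride | CC[C@H](C)C(=O)OC(=O)c1c(Cl)cc(Cl)cc1Cl | intermediate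
29 | (1R,2S)-3-{[(tert-butyldimethylsilyl)oxy]methyl}-1-{(2R,3S)-2-[(1E)-2-{[(tert-butyldimethylsilyl)oxy]methyl}hexa-1,5-dien-1-yl]-4-methylidene-5-oxooxolan-3-yl}-2-[(triethylsilyl)oxy]but-3-en-1-yl (2S)-2-methylbutanoate | C=C1C(=O)O[C@H](/C=C(/CO[Si](C)(C)C(C)(C)C)CCC=C)[C@H]1[C@@H](OC(=O)[C@@H](C)CC)[C@@H](O[Si](CC)(CC)CC)C(=C)CO[Si](C)(C)C(C)(C)C | intermediate
30 | (1R,2S)-3-{[(tert-butyldimethylsilyl)oxy]methyl}-1-{(2R,3S)-2-[(1E)-2-{[(tert-butyldimethylsilyl)oxy]methyl}hexa-1,5-dien-1-yl]-4-methylidene-5-oxooxolan-3-yl}-2-hydroxybut-3-en-1-yl (2S)-2-methylbutanoate | C=C1C(=O)O[C@H](/C=C(/CO[Si](C)(C)C(C)(C)C)CCC=C)[C@H]1[C@@H](OC(=O)[C@@H](C)CC)[C@@H](O)C(=C)CO[Si](C)(C)C(C)(C)C | intermediate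
31 | (1R,2S)-2-acetoxy-3-{[(tert-butyldimethylsilyl)oxy]methyl}-1-{(2R,3S)-2-[(1E)-2-{[(tert-butyldimethylsilyl)oxy]methyl}hexa-1,5-dien-1-yl]-4-methylidene-5-oxooxolan-3-yl}but-3-en-1-yl (2S)-2-methylbutanoate | C=C1C(=O)O[C@H](/C=C(/CO[Si](C)(C)C(C)(C)C)CCC=C)[C@H]1[C@@H](OC(=O)[C@@H](C)CC)[C@@H](OC(C)=O)C(=C)CO[Si](C)(C)C(C)(C)C | intermediate
32 | (3aS,4R,5S,6Z,10E,11aR)-5-acetoxy-6,10-bis({[tert-butyldimethylsilyl]oxy}methyl)-3-methylidene-2-oxo-2,3,3a,4,5,8,9,11a-octahydrocyclodeca[b]furan-4-yl (2S)-2-methylbutanoate | C=C1C(=O)O[C@@H]2/C=C(/CO[Si](C)(C)C(C)(C)C)CC/C=C(/CO[Si](C)(C)C(C)(C)C)[C@H](OC(C)=O)[C@H](OC(=O)[C@@H](C)CC)[C@@H]12 | intermediate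
33 | (3aS,4R,5S,6Z,10E,11aR)-5-acetoxy-6,10-bis(hydroxymethyl)-3-methylidene-2-oxo-2,3,3a,4,5,8,9,11a-octahydrocyclodeca[b]furan-4-yl (2S)-2-methylbutanoate | C=C1C(=O)O[C@@H]2/C=C(/CO)CC/C=C(/CO)[C@H](OC(C)=O)[C@H](OC(=O)[C@@H](C)CC)[C@@H]12 | target

**Step count**
Total: 23 steps. Longest linear sequence: 15 steps (steps 1–4, 6–10, 18–23).

**Three steps most likely to fail, each with a fallback**

Step 6 (asymmetric alkynylation of a β,β-disubstituted enal): the enantiomeric excess may be low, or the sense of induction may be opposite to that assumed. The fallback sets out from 7 and 9 and returns at 11. Alkyne 9 is lithiated (n-BuLi, THF, −78 °C) and added to 7 to give the racemic propargylic alcohol F1. MnO2 (CH2Cl2, rt) oxidises it to the cross-conjugated ynone F2. Reduction with (R)-2-methyl-CBS-oxazaborolidine (0.2 equiv) and catecholborane (toluene, −78 °C) then gives 11; the bulky trisubstituted alkenyl arm acts as the large group and the alkyne as the small one, so hydride is delivered to the face that gives the (R)-carbinol.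

Step 18 (Barbier coupling): the α-silyloxy β,γ-unsaturated aldehyde may isomerise or hydrate in the aqueous zinc medium, and the diastereoselectivity may erode through open transition states. The fallback sets out from 16 and returns at 26. Bromide 16 is borylated with B2pin2 and Pd2(dba)3 (2.5 mol%, toluene, 50 °C) to the allylboronate F3. F3 is combined with 24 under anhydrous conditions with Sc(OTf)3 (10 mol%, toluene, −78 → 0 °C). This allylboration runs strictly through the closed chair transition state, anti to the C6 side chain, and aqueous work-up of the borate gives 26.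

Step 22 (ring-closing metathesis): the hindered C10 methylene may react slowly, and the α-methylene lactone can capture the ruthenium carbene, so dimers or no ring may result. The fallback sets out from 31 and returns at 32. Thiophenol (Et3N cat., CH2Cl2, 0 °C) adds to the exocyclic enoate of 31 to give the sulfide F4 (mixture at C11), which removes the competing acceptor olefin and makes C11 tetrahedral. Ring-closing metathesis of F4 under the step 22 conditions gives the macrocyclic sulfide F5. Oxidation with mCPBA (1.0 equiv, CH2Cl2, −78 °C) gives the sulfoxide F6. Thermal syn-elimination (toluene, NaHCO3, 90 °C), for which the C11 hydrogen is the only β-hydrogen, restores the α-methylene lactone and gives 32.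

**Further compounds**
F1 | step 6 | racemic (5E)-6-{[(tert-butyldimethylsilyl)oxy]methyl}-1-[(4-methoxybenzyl)oxy]deca-5,9-dien-2-yn-4-ol | OC(C#CCOCc1ccc(OC)cc1)/C=C(/CO[Si](C)(C)C(C)(C)C)CCC=C
F2 | step 6 | (5E)-6-{[(tert-butyldimethylsilyl)oxy]methyl}-1-[(4-methoxybenzyl)oxy]deca-5,9-dien-2-yn-4-one | O=C(C#CCOCc1ccc(OC)cc1)/C=C(/CO[Si](C)(C)C(C)(C)C)CCC=C
F3 | step 18 | (5R)-5-[(1E)-2-{[(tert-butyldimethylsilyl)oxy]methyl}hexa-1,5-dien-1-yl]-3-[(4,4,5,5-tetramethyl-1,3,2-dioxaborolan-2-yl)methyl]furan-2(5H)-one | CC1(C)OB(CC2=C[C@H](OC2=O)/C=C(/CO[Si](C)(C)C(C)(C)C)CCC=C)OC1(C)C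
F4 | step 22 | thiophenol adduct of 31 (C13 carries SPh, C11 epimer mixture) | c1ccccc1SCC1C(=O)O[C@H](/C=C(/CO[Si](C)(C)C(C)(C)C)CCC=C)[C@H]1[C@@H](OC(=O)[C@@H](C)CC)[C@@H](OC(C)=O)C(=C)CO[Si](C)(C)C(C)(C)C
F5 | step 22 | macrocyclic sulfide (32 with C11–CH2SPh in place of the exocyclic methylene, C11 epimer mixture) | c1ccccc1SCC1C(=O)O[C@@H]2/C=C(/CO[Si](C)(C)C(C)(C)C)CC/C=C(/CO[Si](C)(C)C(C)(C)C)[C@H](OC(C)=O)[C@H](OC(=O)[C@@H](C)CC)[C@@H]12
F6 | step 22 | macrocyclic sulfoxide (F5 oxidised at sulfur, mixture at S and C11) | O=S(CC1C(=O)O[C@@H]2/C=C(/CO[Si](C)(C)C(C)(C)C)CC/C=C(/CO[Si](C)(C)C(C)(C)C)[C@H](OC(C)=O)[C@H](OC(=O)[C@@H](C)CC)[C@@H]12)c1ccccc1
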